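**Retrosynthetic overview**

1. The target joins ring A (4-methoxyphenyl) through C(=O)–CH2 to ring B, a 2-acylresorcinol. Ring B is numbered C1 (bears the CH2), C3 and C5 (bear the hydroxyls), C4 (bears the 4-methylpentanoyl group); there is no stereocentre.
2. The strategy rests on this feature: the acyl-bearing C4 is the neighbour of the oxygen-bearing C3 and has the second oxygen (C5) on its other side. The C3–O and C4–C(=O) bonds are therefore cut together, back to a C3≡C4 aryne polarised by an alkoxy group on C5 and to 4-methylpentanoic acid.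
3. The ArC(=O)CH2 link is carried as a diaryl alkyne (Sonogashira coupling) and unmasked late by hydration, whose direction is fixed by the para-methoxy group of ring A.
4. The aryne precursor (a silyl triflate) comes from 5-bromoresorcinol by monobenzylation, Sonogashira coupling, carbamate-directed silylation at C4 and carbamate-to-triflate exchange.
5. No ring is formed in the route: rings A and B are both bought as benzene rings and only substituents are installed; the benzyl group is removed last.

Key step: step 6

**Route**

Step 1
Reactants: 1 5-bromobenzene-1,3-diol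
Product: 2 3-(benzyloxy)-5-bromophenol
Conditions: BnBr (0.9 equiv), K2CO3 (1.0 equiv), DMF, rt
Reagents that add atoms: benzyl bromide, BrCc1ccccc1
Why: Williamson etherification of the symmetric diol with a slight deficit of benzyl bromide should give the mono-ether as the main product of a statistical alkylation, the dibenzyl ether and unreacted diol being separable by chromatography and the diol recyclable.

Step 2
Reactants: 2 3-(benzyloxy)-5-bromophenol; 3 1-ethynyl-4-methoxybenzene
Product: 4 3-(benzyloxy)-5-[(4-methoxyphenyl)ethynyl]phenol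
Conditions: Pd(PPh3)2Cl2 (3 mol%), CuI (5 mol%), Et3N/DMF, 70 °C, degassed
Reagents that add atoms: none
Why: Sonogashira coupling should proceed because the C–Br bond lies meta to both oxygens and so is not deactivated by resonance donation, and the free phenol is tolerated under amine base.

Step 3
Reactants: 4 3-(benzyloxy)-5-[(4-methoxyphenyl)ethynyl]phenol
Product: 5 3-(benzyloxy)-5-[(4-methoxyphenyl)ethynyl]phenyl N-isopropylcarbamate
Conditions: i-PrNCO (1.5 equiv), Et3N (0.2 equiv), CH2Cl2, rt
Reagents that add atoms: isopropyl isocyanate, CC(C)N=C=O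
Why: Base-catalysed addition of the phenol to the isocyanate should give the N–H carbamate, which serves as the strongest directing group on ring B and can later be removed under mild base.

Step 4
Reactants: 5 3-(benzyloxy)-5-[(4-methoxyphenyl)ethynyl]phenyl N-isopropylcarbamate
Product: 9 3-(benzyloxy)-5-[(4-methoxyphenyl)ethynyl]-2-(trimethylsilyl)phenyl N-isopropylcarbamate, via N-silyl carbamate 6 (not isolated), via aryllithium 7 (not isolated), via bis-silyl carbamate 8 (not isolated)
Conditions: TBSOTf, TMEDA, Et2O, 0 °C to rt; n-BuLi, TMEDA, −78 °C; TMSCl, −78 °C to rt; aq. NaHSO4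
Reagents that add atoms: chlorotrimethylsilane, C[Si](C)(C)Cl
Why: Directed ortho-metalation: once in situ N-silylation has masked the N–H, the carbamate and the benzyloxy group together should direct n-BuLi/TMEDA to the ring carbon between them (C4) faster at −78 °C than benzylic deprotonation or addition to the diaryl alkyne, and TMSCl quench followed by acidic work-up (loss of the N-silyl group) should give 9.

Step 5
Reactants: 9 3-(benzyloxy)-5-[(4-methoxyphenyl)ethynyl]-2-(trimethylsilyl)phenyl N-isopropylcarbamate
Product: 11 3-(benzyloxy)-5-[(4-methoxyphenyl)ethynyl]-2-(trimethylsilyl)phenyl trifluoromethanesulfonate, via silyl phenol 10 (not isolated)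
Conditions: DBU, Et2NH, MeCN, 40 °C; then PhNTf2, rt
Reagents that add atoms: N-phenylbis(trifluoromethanesulfonimide), O=S(=O)(N(c1ccccc1)S(=O)(=O)C(F)(F)F)C(F)(F)F
Why: E1cB cleavage of the N-monosubstituted carbamate (DBU removes the N–H, isopropyl isocyanate is expelled and scavenged by Et2NH as a urea) should release the phenoxide, which is triflated in the same flask by PhNTf2 so that the silyl phenol need not be handled.

Step 6
Reactants: 11 3-(benzyloxy)-5-[(4-methoxyphenyl)ethynyl]-2-(trimethylsilyl)phenyl trifluoromethanesulfonate; 12 4-methylpentanoic acid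
Product: 14 1-{2-(benzyloxy)-6-hydroxy-4-[(4-methoxyphenyl)ethynyl]phenyl}-4-methylpentan-1-one, via aryne 13 (not isolated)
Conditions: CsF (4 equiv), 12 (1.2 equiv), THF, 125 °C, sealed tube
Reagents that add atoms: none
Why: Fluoride attacks silicon of 11 and triflate leaves from the neighbouring carbon, giving aryne 13 with the triple bond between C3 and C4 of ring B; cesium 4-methylpentanoate adds through oxygen at C3, and the aryl anion so formed at C4 attacks the carbonyl of the new aryl ester through a four-membered transition state that collapses to the ortho-acyl phenoxide, a net insertion of the aryne into the acid C–O bond that forms the C3–O and C4–C(=O) bonds. The closest known reaction type is the fluoride-induced insertion of silyl-triflate-derived arynes into carboxylic acids in hot THF, which gives ortho-hydroxyaryl ketones, including from 3-alkoxyarynes. No ring of the target is closed, the four-membered arrangement only relays the acyl group from oxygen to carbon, and no stereocentre is created. The selectivity needed is the site of carboxylate addition: the C5 benzyloxy group distorts the aryne by its inductive pull so that the nucleophile attacks the distal carbon C3 and the charge develops at C4 next to oxygen, which is the carbon that must carry the acyl group. The high temperature should favour the intramolecular acyl shift over protonation of the aryl anion, and the diaryl alkyne, the benzyl ether and the methyl ether are inert to fluoride and to the aryne.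

Step 7
Reactants: 14 1-{2-(benzyloxy)-6-hydroxy-4-[(4-methoxyphenyl)ethynyl]phenyl}-4-methylpentan-1-one
Product: 15 1-{2-(benzyloxy)-6-hydroxy-4-[2-(4-methoxyphenyl)-2-oxoethyl]phenyl}-4-methylpentan-1-one
Conditions: p-TsOH·H2O (0.3 equiv), EtOH/H2O, 80 °C
Reagents that add atoms: water, O
Why: Brønsted acid-catalysed Markovnikov hydration: protonation at the alkyne carbon attached to the acyl-deactivated ring B should give the vinyl cation stabilised by the para-methoxyphenyl ring, so water enters at the anisyl-bearing carbon and tautomerisation places the ketone beside ring A.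

Step 8
Reactants: 15 1-{2-(benzyloxy)-6-hydroxy-4-[2-(4-methoxyphenyl)-2-oxoethyl]phenyl}-4-methylpentan-1-one
Product: 16 1-{2,6-dihydroxy-4-[2-(4-methoxyphenyl)-2-oxoethyl]phenyl}-4-methylpentan-1-one
Conditions: H2 (1 atm), Pd/C (10%), EtOAc, rt
Reagents that add atoms: none
Why: Heterogeneous hydrogenolysis of the benzyl aryl ether should be much faster than reduction of the two aryl ketones under neutral conditions at atmospheric pressure, and the methyl ether is untouched.

**Compound list**

1 | 5-bromobenzene-1,3-diol | Oc1cc(O)cc(Br)c1 | starting material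
2 | 3-(benzyloxy)-5-bromophenol | Oc1cc(Br)cc(OCc2ccccc2)c1 | intermediate
3 | 1-ethynyl-4-methoxybenzene | C#Cc1ccc(OC)cc1 | starting material
4 | 3-(benzyloxy)-5-[(4-methoxyphenyl)ethynyl]phenol | COc1ccc(C#Cc2cc(O)cc(OCc3ccccc3)c2)cc1 | intermediate
5 | 3-(benzyloxy)-5-[(4-methoxyphenyl)ethynyl]phenyl N-isopropylcarbamate | COc1ccc(C#Cc2cc(OC(=O)NC(C)C)cc(OCc3ccccc3)c2)cc1 | intermediate
6 | 3-(benzyloxy)-5-[(4-methoxyphenyl)ethynyl]phenyl N-(tert-butyldimethylsilyl)-N-isopropylcarbamate (not isolated) | COc1ccc(C#Cc2cc(OC(=O)N(C(C)C)[Si](C)(C)C(C)(C)C)cc(OCc3ccccc3)c2)cc1 | intermediate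
7 | {2-(benzyloxy)-6-[(N-(tert-butyldimethylsilyl)-N-isopropylcarbamoyl)oxy]-4-[(4-methoxyphenyl)ethynyl]phenyl}lithium (not isolated) | COc1ccc(C#Cc2cc(OC(=O)N(C(C)C)[Si](C)(C)C(C)(C)C)c([Li])c(OCc3ccccc3)c2)cc1 | intermediate
8 | 3-(benzyloxy)-5-[(4-methoxyphenyl)ethynyl]-2-(trimethylsilyl)phenyl N-(tert-butyldimethylsilyl)-N-isopropylcarbamate (not isolated) | COc1ccc(C#Cc2cc(OC(=O)N(C(C)C)[Si](C)(C)C(C)(C)C)c([Si](C)(C)C)c(OCc3ccccc3)c2)cc1 | intermediate
9 | 3-(benzyloxy)-5-[(4-methoxyphenyl)ethynyl]-2-(trimethylsilyl)phenyl N-isopropylcarbamate | COc1ccc(C#Cc2cc(OC(=O)NC(C)C)c([Si](C)(C)C)c(OCc3ccccc3)c2)cc1 | intermediate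
10 | 3-(benzyloxy)-5-[(4-methoxyphenyl)ethynyl]-2-(trimethylsilyl)phenol (not isolated) | COc1ccc(C#Cc2cc(O)c([Si](C)(C)C)c(OCc3ccccc3)c2)cc1 | intermediate
11 | 3-(benzyloxy)-5-[(4-methoxyphenyl)ethynyl]-2-(trimethylsilyl)phenyl trifluoromethanesulfonate | COc1ccc(C#Cc2cc(OCc3ccccc3)c([Si](C)(C)C)c(OS(=O)(=O)C(F)(F)F)c2)cc1 | intermediate
12 | 4-methylpentanoic acid | CC(C)CCC(=O)O | starting material
13 | 3-(benzyloxy)-5-[(4-methoxyphenyl)ethynyl]benzyne, triple bond between C3 and C4 of ring B (not isolated) | COc1ccc(C#CC2=CC#CC(OCc3ccccc3)=C2)cc1 | intermediate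
14 | 1-{2-(benzyloxy)-6-hydroxy-4-[(4-methoxyphenyl)ethynyl]phenyl}-4-methylpentan-1-one | COc1ccc(C#Cc2cc(O)c(C(=O)CCC(C)C)c(OCc3ccccc3)c2)cc1 | intermediate
15 | 1-{2-(benzyloxy)-6-hydroxy-4-[2-(4-methoxyphenyl)-2-oxoethyl]phenyl}-4-methylpentan-1-one | COc1ccc(C(=O)Cc2cc(O)c(C(=O)CCC(C)C)c(OCc3ccccc3)c2)cc1 | intermediate
16 | 1-{2,6-dihydroxy-4-[2-(4-methoxyphenyl)-2-oxoethyl]phenyl}-4-methylpentan-1-one | COc1ccc(C(=O)Cc2cc(O)c(C(=O)CCC(C)C)c(O)c2)cc1 | target

**Step count**

Total step count: 8 steps. Longest linear sequence: 8 steps (from 1 to 16).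

**Steps most likely to fail**

Step 6 (aryne insertion). The aryl anion at the crowded carbon between two oxygens may be protonated, or the product phenoxide may be arylated by a second aryne, before the acyl shift takes place. Either would give an aryl ester or a diaryl ether in place of the ketone. The fallback brings in the acyl group by directed lithiation, sets out from 4 and comes back at 14. The phenol of 4 is capped with MOMCl and i-Pr2NEt in CH2Cl2 to give 1-(benzyloxy)-3-(methoxymethoxy)-5-[(4-methoxyphenyl)ethynyl]benzene F1. n-BuLi/TMEDA in THF at −20 °C should metalate the carbon between the two ether oxygens, and 4-methylpentanal traps the aryllithium to give racemic 1-{2-(benzyloxy)-6-(methoxymethoxy)-4-[(4-methoxyphenyl)ethynyl]phenyl}-4-methylpentan-1-ol F2. Oxidation with Dess–Martin periodinane gives 1-{2-(benzyloxy)-6-(methoxymethoxy)-4-[(4-methoxyphenyl)ethynyl]phenyl}-4-methylpentan-1-one F3. Dilute HCl in MeOH at rt should remove the acetal beside the carbonyl without touching the benzyl ether or the alkyne, giving 14.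

Step 4 (directed silylation). Butyllithium may deprotonate the benzylic OCH2 (followed by a Wittig shift on warming) or add across the diaryl alkyne, or incomplete N-silylation may let the carbamate collapse. The fallback makes the C–Si bond by iodine–lithium exchange and an O-to-C silyl shift instead of by deprotonation; it sets out from 1 and 3 and comes back at 11. Sonogashira coupling of 1 with 3 gives 5-[(4-methoxyphenyl)ethynyl]benzene-1,3-diol F4. Iodination with I2 and NaHCO3 in aqueous THF at 0 °C should enter between the two hydroxyls, as is usual for resorcinols, to give 2-iodo-5-[(4-methoxyphenyl)ethynyl]benzene-1,3-diol F5. Statistical monobenzylation (BnBr, K2CO3, DMF) gives 3-(benzyloxy)-2-iodo-5-[(4-methoxyphenyl)ethynyl]phenol F6, and hexamethyldisilazane gives {3-(benzyloxy)-2-iodo-5-[(4-methoxyphenyl)ethynyl]phenoxy}trimethylsilane F7. One equivalent of n-BuLi in THF at −78 °C should undergo exchange at iodine far faster than any deprotonation or addition, the retro-Brook shift then delivers the lithium salt of 10, and Tf2O converts it into 11.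

Step 7 (alkyne hydration). In the hot acidic medium the benzyl ether may be lost with transfer of the benzyl cation to the electron-rich rings, or water may add sluggishly to the alkyne deactivated by the acyl group of ring B. The fallback reverses the order of the last two operations and changes the mode of alkyne activation; it sets out from 14 and comes back at 16. BCl3 with pentamethylbenzene as cation scavenger in CH2Cl2 at −78 °C should cleave the benzyl ether beside the carbonyl while sparing the methyl ether, giving 1-{2,6-dihydroxy-4-[(4-methoxyphenyl)ethynyl]phenyl}-4-methylpentan-1-one F8. Hydration under π-acid catalysis by monovalent gold (Ph3PAuCl/AgOTf, dioxane/H2O, 80 °C), in a nearly neutral medium and with the same electronic bias toward the anisyl-bearing carbon, should then give 16 directly.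

**Further compounds**

F1 | step 6 | 1-(benzyloxy)-3-(methoxymethoxy)-5-[(4-methoxyphenyl)ethynyl]benzene | COCOc1cc(OCc2ccccc2)cc(C#Cc2ccc(OC)cc2)c1
F2 | step 6 | 1-{2-(benzyloxy)-6-(methoxymethoxy)-4-[(4-methoxyphenyl)ethynyl]phenyl}-4-methylpentan-1-ol (racemic) | COCOc1cc(C#Cc2ccc(OC)cc2)cc(OCc2ccccc2)c1C(O)CCC(C)C
F3 | step 6 | 1-{2-(benzyloxy)-6-(methoxymethoxy)-4-[(4-methoxyphenyl)ethynyl]phenyl}-4-methylpentan-1-one | COCOc1cc(C#Cc2ccc(OC)cc2)cc(OCc2ccccc2)c1C(=O)CCC(C)C
F4 | step 4 | 5-[(4-methoxyphenyl)ethynyl]benzene-1,3-diol | COc1ccc(C#Cc2cc(O)cc(O)c2)cc1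
F5 | step 4 | 2-iodo-5-[(4-methoxyphenyl)ethynyl]benzene-1,3-diol | COc1ccc(C#Cc2cc(O)c(I)c(O)c2)cc1
F6 | step 4 | 3-(benzyloxy)-2-iodo-5-[(4-methoxyphenyl)ethynyl]phenol | COc1ccc(C#Cc2cc(O)c(I)c(OCc3ccccc3)c2)cc1
F7 | step 4 | {3-(benzyloxy)-2-iodo-5-[(4-methoxyphenyl)ethynyl]phenoxy}trimethylsilane | COc1ccc(C#Cc2cc(O[Si](C)(C)C)c(I)c(OCc3ccccc3)c2)cc1
F8 | step 7 | 1-{2,6-dihydroxy-4-[(4-methoxyphenyl)ethynyl]phenyl}-4-methylpentan-1-one | COc1ccc(C#Cc2cc(O)c(C(=O)CCC(C)C)c(O)c2)cc1
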